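## The problem

The ring atoms are numbered C1 = C(OH)(CH2OBz), C2 = ketone, C3 = CH2, C4 = CHOH, C5 = CHOBz, C6 = CHOH, with the exocyclic carbon as C7. The bicyclic intermediates carry the same locants.

Target 19 is one cyclohexanone ring in which every carbon except C3 bears oxygen, so the difficulty lies in placing four contiguous stereocentres, not in building a skeleton. These are C1 (S, a quaternary carbinol), C6 (S), C5 (R) and C4 (R). The C1 and C6 hydroxyls are cis, the C5 benzoate is trans to the C6 hydroxyl, and the C4 hydroxyl is cis to the C5 benzoate.

C1 cannot be corrected once made, so it must be set absolutely. In a rigid frame it can then dictate C6 (same face), C5 (inversion at an epoxide) and C4 (addition anti to that epoxide).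

The fragile groups are:
- the β-hydroxy ketone C2/C4, which dehydrates to the enone with acid or base;
- the α-ketol C1/C2, which base can rearrange or cleave;
- the two benzoates, which can be saponified or can migrate to the neighbouring C4 or C6 hydroxyl.

Strong base and hot acid are therefore excluded late, and the primary benzoate is best carried from the start. The C4 oxygen cannot be added to a C3=C4 enone by simple hydration: that addition is reversible and would be expected to come anti to the C5 benzoate, the wrong face.

The enabling feature is that C4–C5–C6–C1(–C7), with oxygen on C1 and C4, is a 2-substituted furan in disguise, and C2–C3 is a ketene equivalent. In the 7-oxabicyclo[2.2.1]heptene formed by their cycloaddition, the bridge oxygen is the future C1 hydroxyl oxygen. Because C4 is β to the C2 ketone, the bridge can later be opened by β-elimination.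

## Retrosynthesis

**19 from 17 (C3–O cleaved, C3–H made last).** Target 19 is read as the product of reductive Cα–O cleavage of the α,β-epoxy ketone 17. The alternative, hydration of an enone, would be reversible and face-ambiguous. This cut fixes C4–O beforehand and lets the sensitive β-hydroxy ketone appear only in the final, buffered step. The forward reaction must touch the epoxy ketone and leave the α-ketol and both esters alone.

**17 from 16 (C5–O benzoate bond).** The C5 benzoate is cut back to the oxirane of bis-epoxide 16. Opening at C5 with inversion gives the trans C5/C6 relationship and frees the C6 hydroxyl in one operation. The neighbouring option, selective acylation of a triol, would have to distinguish three secondary hydroxyls. The forward step must choose C5 over C6; the free C1 hydroxyl, cis to this oxirane, is kept as the directing group.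

**16 from 14 (C3–O and C4–O of the second oxirane).** Removing the C3–C4 oxirane gives epoxy enone 14. In the forward sense a peroxide anion adds to C4 anti to the existing oxirane, which is exactly the face the target needs at C4. The precursor has two stereocentres fewer. The C1 oxygen stays silylated so that the basic step cannot attack the ketol.

**14 from 12 (C4–O bridge bond re-formed).** Reconnecting the C1 oxygen to C4 gives the 7-oxabicyclo[2.2.1]heptan-2-one 12. The forward reaction is β-elimination of the bridge from the C3 enol derivative. The bicycle is simpler to control than the monocycle: its exo face is unambiguous, and it holds C1, C5 and C6 in one rigid unit.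

**12 from 9, 8 and 7 (functional-group changes at C2 and C5/C6).** The ketone of 12 comes from the α-bromo acid 9 by Curtius degradation. This is preferred to the nitrile–hydroxide route because the benzoate would not survive hydroxide. The exo oxirane of 9 comes from alkene 8, and acid 8 from aldehyde 7. Epoxidation precedes ketone formation because a peracid would attack the strained ketone in a Baeyer–Villiger reaction. It also precedes the heated Curtius step because the saturated bicycle can no longer undergo cycloreversion.

**7 from 3 and 6 (C1–C2 and C3–C4).** The two ring bonds are cut in a Diels–Alder sense to furfuryl benzoate 3 and 2-bromoacrolein 6. This removes the carbocycle and all three stereocentres of 7 at once and leaves two achiral, flat reagents. The forward reaction must deliver the 1,2-regiochemistry, the exo-formyl orientation and one enantioface.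

**3 from 1 and 2; 6 from 4.** Ester 3 is the benzoate of furfuryl alcohol 1 and benzoyl chloride 2. Dienophile 6 is made from acrolein 4 by bromination and dehydrobromination.

## Roads not taken

**Alternative 1: enzymatic dihydroxylation of benzoic acid.** The cut is at the C1–O and C2–O bonds. In the forward step a benzoate 1,2-dioxygenase in whole cells adds O2 to the ipso and ortho carbons of benzoic acid A1 and gives the cis-diol acid A2.
- Merits: the quaternary carbinol C1 is obtained in one step as a single enantiomer, C2 is already oxygenated (its carbinol is oxidised to the ketone), and the carboxyl is the future C7.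
- Weak points: a blocked mutant strain and fermentation are needed, and A2 rearomatises easily by loss of water. Its diene C3=C4–C5=C6 must then receive oxygen at C4, C5 and C6 and hydrogen at C3, with three secondary centres controlled only by C1 across a flat ring. The α-ketol appears early.
- Comparison: this road secures C1 more reliably than an untested asymmetric cycloaddition and is probably shorter to a C1/C2-functionalised ring; in those respects it is better. The chosen plan offers a rigid bicycle in which C6, C5 and C4 follow from exo-epoxidation, inversion and anti-epoxidation. It also has the C7 benzoate present from the first step and needs purely chemical operations.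

**Alternative 2: intramolecular Morita–Baylis–Hillman closure.** The cut is at C1–C6. In the forward step PMe3 adds to the vinyl ketone of the acyclic keto aldehyde A3, and the resulting enolate attacks the C6 aldehyde to give the exo-methylene ketol A4.
- Merits: C4 and C5 come with their oxygens from a chiral precursor, so there is no late C4 problem. The ring is closed under mild conditions.
- Weak points: C6 is set only by substrate control in the aldol step. The C5 centre of A3 is α to an aldehyde and can epimerise. The C4 silyloxy group of A3 and A4 is β to the ketone and can be eliminated. The exocyclic alkene of A4 must then be dihydroxylated so that the C1 hydroxyl is cis to the C6 hydroxyl, whereas attack anti to the allylic C6 oxygen, the usual preference, would give the trans arrangement.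
- Comparison: this road is better in having C4–O in place from the beginning. The chosen plan spends two steps on C4 but sets C1 by catalyst control and derives C6 from it, which is the relationship the other road is least able to guarantee.

**Alternative 3: D-mannose and enol ether ring-closing metathesis.** The cut is at C2=C3. In the forward step the second-generation Grubbs catalyst RuCl2(PCy3)(H2IMes)(=CHPh) closes the ring from D-mannose A5 after elaboration and gives the cyclic enol ether A6. Hydrolysis of A6 reveals the C2 ketone and the C3 methylene.
- Merits: C4, C5 and C6 come from the sugar with certainty, and the C4 oxygen never has to be introduced.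
- Weak points: the sequence from A5 is long and heavy in protecting groups. C1 must be created by a diastereoselective addition to a ketone. Metathesis onto an electron-rich 1-ethoxyvinyl group is slow. After the acetonide of A6 is removed, the C5 hydroxyl must be benzoylated selectively beside the cis C4 hydroxyl.
- Comparison: this road is the safest in stereochemistry at the three secondary carbinols. The chosen plan is roughly half as long and avoids the late differentiation of hydroxyls.

Key step: step 3

Assumption: the facial sense of the catalyst is taken from the accepted model for 2-substituted acroleins (boron-bound s-trans enal held by a formyl C–H···O contact over one phenyl ring). For an exo-formyl transition state this assigns adduct 7 to the catalyst from (R)-α,α-diphenylprolinol; the (S)-catalyst would give its mirror image.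

## Route

Step 1
Reactants: 1 furfuryl alcohol; 2 benzoyl chloride
Product: 3 furfuryl benzoate
Conditions: Et3N, DMAP (cat.), CH2Cl2, 0 °C → rt
Reagents that add atoms: none
Why: Nucleophilic acyl substitution (O-benzoylation) of a primary alcohol; the amine base keeps the acid-sensitive furfuryl system from polymerising, and no stereocentre is involved.

Step 2
Reactants: 4 acrolein
Product: 6 2-bromoacrolein, via 2,3-dibromopropanal 5 (not isolated)
Conditions: Br2, CH2Cl2, −78 → 0 °C; then Et3N, 0 °C
Reagents that add atoms: bromine, BrBr
Why: Electrophilic addition of bromine to the alkene followed by E1cB loss of HBr from the acidic α-position is the standard preparation of this dienophile; it should be distilled and used fresh because it polymerises.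

Step 3
Reactants: 3 furfuryl benzoate (excess); 6 2-bromoacrolein
Product: 7 [(1R,2S,4S)-2-bromo-2-formyl-7-oxabicyclo[2.2.1]hept-5-en-1-yl]methyl benzoate (formyl exo, bromine endo)
Conditions: (R)-B-(o-tolyl)oxazaborolidinium triflimide [C24H25BNO][N(SO2CF3)2] (20 mol %), CH2Cl2, −78 °C; Et3N quench at −78 °C
Reagents that add atoms: none
Why: This is a Lewis-acid-catalysed Diels–Alder reaction, the closest known type being the oxazaborolidinium-catalysed addition of 2-haloacroleins to furan and cyclopentadiene. The aldehyde of 6 binds to boron anti to its vinyl group and is held by a formyl C–H···O contact, so the s-trans enal lies over one phenyl ring and only the opposite face is open to the diene. Bond formation should be concerted but asynchronous: the free α-carbon of 3 (largest HOMO coefficient) bonds first to the CH2 terminus of 6 (largest LUMO coefficient), and the substituted α-carbon then closes onto the bromine-bearing carbon, which gives the 1,2-regiochemistry needed for C1–C2. The six-membered carbocycle C1–C6 is closed by this suprafacial [4+2] addition, the furan oxygen becoming the one-atom bridge between C1 and C4. C1 (R in 7, the later S carbinol) and C4 are set together by the catalyst-controlled dienophile face combined with the exo-formyl, endo-bromine orientation that 2-haloacroleins prefer. C2 follows from that orientation; C2 and C4 are erased later. The step needs regioselection, exo-formyl selection and one enantioface: the first rests on the polarisation of the 2-substituted furan, the other two on the dienophile and the catalyst. The reaction is run and quenched cold because furan adducts cyclorevert.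

Step 4
Reactants: 7 bromo aldehyde adduct
Product: 8 (1R,2S,4S)-1-(benzoyloxymethyl)-2-bromo-7-oxabicyclo[2.2.1]hept-5-ene-2-carboxylic acid
Conditions: NaClO2, NaH2PO4, 2-methyl-2-butene, t-BuOH/H2O, 0 °C (crude 7, kept cold)
Reagents that add atoms: sodium chlorite, [Na+].[O-]Cl=O
Why: Pinnick oxidation of an aldehyde that has no α-hydrogen; the alkene scavenger removes HOCl so the strained ring alkene and the benzoate are untouched, and no stereocentre can epimerise.

Step 5
Reactants: 8 bromo acid
Product: 9 1-(benzoyloxymethyl)-2-endo-bromo-5,6-exo-epoxy-7-oxabicyclo[2.2.1]heptane-2-exo-carboxylic acid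
Conditions: mCPBA, CH2Cl2, rt
Reagents that add atoms: 3-chloroperbenzoic acid, O=C(OO)c1cccc(Cl)c1
Why: Prilezhaev epoxidation of the strained C5=C6 alkene from the exo face, syn to the bridge oxygen and away from the C2–C3 bridge with its endo bromine; this sets C5 and C6 with the oxirane oxygen cis to the future C1 hydroxyl, and the saturated product can no longer cyclorevert.

Step 6
Reactants: 9 epoxy bromo acid
Product: 12 1-(benzoyloxymethyl)-5,6-exo-epoxy-7-oxabicyclo[2.2.1]heptan-2-one, via acyl azide 10 (not isolated), via bromo isocyanate 11 (not isolated)
Conditions: (PhO)2P(O)N3, Et3N, PhMe, rt → 80 °C; then AcOH/H2O, NaOAc, 50 °C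
Reagents that add atoms: water, O; diphenylphosphoryl azide, [N-]=[N+]=NP(=O)(Oc1ccccc1)Oc1ccccc1 (supplies the nitrogen of 10 and 11 only)
Why: Curtius rearrangement with retention at C2, then hydrolysis of the α-bromo isocyanate: the carbamic acid loses CO2, the geminal bromo amine collapses to an iminium ion and water gives the ketone, which is the classical unmasking of an α-haloacrylic dienophile as a ketene equivalent. The medium stays neutral to weakly acidic, so the benzoate and the hindered exo oxirane should survive.

Step 7
Reactants: 12 epoxy ketone
Product: 14 (4S,5S,6S)-6-(benzoyloxymethyl)-4,5-epoxy-6-(trimethylsilyloxy)cyclohex-2-en-1-one (C1–OSiMe3, C3=C4 enone, C5–C6 oxirane cis to the silyloxy group in the target numbering), via trimethylsilyl enol ether 13 (not isolated)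
Conditions: TMSOTf, Et3N, CH2Cl2, 0 °C → rt
Reagents that add atoms: trimethylsilyl trifluoromethanesulfonate, C[Si](C)(C)OS(=O)(=O)C(F)(F)F
Why: Silyl triflate–amine β-elimination, a known opening of 7-oxabicyclo[2.2.1]heptan-2-ones: only C3 can enolise because C1 is quaternary, silylation makes the bridge oxygen a leaving group at C4, and release of bicyclic strain drives C4–O cleavage to the enone with the oxygen retained on C1 as its silyl ether. C1, C5 and C6 are untouched, and the oxirane has no removable β-hydrogen that would allow isomerisation to an allylic ether.

Step 8
Reactants: 14 silylated epoxy enone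
Product: 16 (2S,3S,4S,5S,6S)-6-(benzoyloxymethyl)-2,3:4,5-diepoxy-6-hydroxycyclohexan-1-one (trans bis-epoxide; C5–C6 oxirane cis and C3–C4 oxirane trans to the C1 hydroxyl in the target numbering), via silylated bis-epoxide 15 (not isolated)
Conditions: t-BuOOH, DBU, CH2Cl2, 0 °C; then citric acid, MeOH, 0 °C
Reagents that add atoms: tert-butyl hydroperoxide, CC(C)(C)OO
Why: Weitz–Scheffer epoxidation: the peroxide anion adds to C4 anti to the adjacent C5–O bond of the existing oxirane and the enolate closes at C3, so the new oxirane is trans to the old one and C4–O has the target configuration. The C1 oxygen stays silylated during the basic stage to protect the α-ketol and the benzoate, and the tertiary trimethylsilyl ether is then cleaved by mild acid methanolysis.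

Step 9
Reactants: 16 bis-epoxide ketol
Product: 17 (2S,3S,4S,5S,6S)-4-(benzoyloxy)-6-(benzoyloxymethyl)-2,3-epoxy-5,6-dihydroxycyclohexan-1-one (C5–OBz trans to C6–OH, C3–C4 oxirane retained)
Conditions: Ti(OiPr)4, PhCO2H, CH2Cl2, rt
Reagents that add atoms: benzoic acid, O=C(O)c1ccccc1
Why: Titanium tetraisopropoxide-mediated opening of a 2,3-epoxy alcohol by a carboxylic acid: the C1 hydroxyl, cis to the C5–C6 oxirane, binds titanium together with the oxirane oxygen and the benzoate is delivered to the distal carbon C5 from the opposite face (SN2, inversion). C6 is further shielded by the quaternary C1, and the electron-poor epoxy ketone has no cis hydroxyl to activate it.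

Step 10
Reactants: 17 epoxy ketone dibenzoate
Product: 19 [(1S,2S,3R,4R)-3-benzoyloxy-1,2,4-trihydroxy-6-oxocyclohexyl]methyl benzoate (target), via phenylseleno ketone 18 (not isolated)
Conditions: (PhSe)2, NaBH4, EtOH; then AcOH and 17, 0 °C → rt
Reagents that add atoms: none
Why: Reductive cleavage of an α,β-epoxy ketone by sodium phenylseleno(triethoxy)borate: selenide opens the oxirane at the α-carbon C3, a second selenide removes selenium from 18 to give the enolate, and acetic acid protonates it. The C4–O bond is never broken, so C4 keeps the configuration set in step 8, and the buffered medium should spare the esters, the α-ketol and the new β-hydroxy ketone.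

## Compound list

1 | furfuryl alcohol | OCc1ccco1 | starting material
2 | benzoyl chloride | O=C(Cl)c1ccccc1 | starting material
3 | furfuryl benzoate | O=C(OCc1ccco1)c1ccccc1 | intermediate
4 | acrolein | C=CC=O | starting material
5 | 2,3-dibromopropanal (racemic) | O=CC(Br)CBr | intermediate
6 | 2-bromoacrolein | C=C(Br)C=O | intermediate
7 | [(1R,2S,4S)-2-bromo-2-formyl-7-oxabicyclo[2.2.1]hept-5-en-1-yl]methyl benzoate | O=C(c1ccccc1)OC[C@@]23O[C@@H](C[C@@]2(Br)C=O)C=C3 | intermediate
8 | (1R,2S,4S)-1-(benzoyloxymethyl)-2-bromo-7-oxabicyclo[2.2.1]hept-5-ene-2-carboxylic acid | O=C(c1ccccc1)OC[C@@]23O[C@@H](C[C@@]2(Br)C(=O)O)C=C3 | intermediate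
9 | 1-(benzoyloxymethyl)-2-endo-bromo-5,6-exo-epoxy-7-oxabicyclo[2.2.1]heptane-2-exo-carboxylic acid | O=C(c1ccccc1)OC[C@@]23O[C@@H](C[C@@]2(Br)C(=O)O)[C@@H]4O[C@H]34 | intermediate
10 | acyl azide of 9 | O=C(c1ccccc1)OC[C@@]23O[C@@H](C[C@@]2(Br)C(=O)N=[N+]=[N-])[C@@H]4O[C@H]34 | intermediate
11 | 1-(benzoyloxymethyl)-2-endo-bromo-5,6-exo-epoxy-2-exo-isocyanato-7-oxabicyclo[2.2.1]heptane | O=C(c1ccccc1)OC[C@@]23O[C@@H](C[C@@]2(Br)N=C=O)[C@@H]4O[C@H]34 | intermediate
12 | 1-(benzoyloxymethyl)-5,6-exo-epoxy-7-oxabicyclo[2.2.1]heptan-2-one | O=C(c1ccccc1)OC[C@@]23O[C@@H](CC2=O)[C@@H]4O[C@H]34 | intermediate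
13 | trimethylsilyl enol ether of 12 (C2=C3) | O=C(c1ccccc1)OC[C@@]23O[C@@H](C=C2O[Si](C)(C)C)[C@@H]4O[C@H]34 | intermediate
14 | (4S,5S,6S)-6-(benzoyloxymethyl)-4,5-epoxy-6-(trimethylsilyloxy)cyclohex-2-en-1-one | O=C(OC[C@@]1(O[Si](C)(C)C)C(=O)C=C[C@@H]2O[C@H]12)c1ccccc1 | intermediate
15 | trimethylsilyl ether of 16 | O=C(OC[C@@]1(O[Si](C)(C)C)C(=O)[C@H]2O[C@H]2[C@@H]3O[C@H]13)c1ccccc1 | intermediate
16 | (2S,3S,4S,5S,6S)-6-(benzoyloxymethyl)-2,3:4,5-diepoxy-6-hydroxycyclohexan-1-one | O=C(OC[C@@]1(O)C(=O)[C@H]2O[C@H]2[C@@H]3O[C@H]13)c1ccccc1 | intermediate
17 | (2S,3S,4S,5S,6S)-4-(benzoyloxy)-6-(benzoyloxymethyl)-2,3-epoxy-5,6-dihydroxycyclohexan-1-one | O=C(OC[C@@]1(O)C(=O)[C@H]2O[C@H]2[C@@H](OC(=O)c2ccccc2)[C@@H]1O)c1ccccc1 | intermediate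
18 | C3-phenylseleno derivative of 19 (selenium trans to the C4 hydroxyl) | O=C(OC[C@@]1(O)C(=O)[C@H]([Se]c2ccccc2)[C@@H](O)[C@@H](OC(=O)c2ccccc2)[C@@H]1O)c1ccccc1 | intermediate
19 | [(1S,2S,3R,4R)-3-benzoyloxy-1,2,4-trihydroxy-6-oxocyclohexyl]methyl benzoate | O=C(OC[C@@]1(O)C(=O)C[C@@H](O)[C@@H](OC(=O)c2ccccc2)[C@@H]1O)c1ccccc1 | target

## Step count and least certain steps

Total: 10 steps. Longest linear sequence: 9 steps (steps 1 and 3–10; the branch through step 2 is equally long).

**Step 3 (key step).** The most likely failure is a stepwise course: after the first C–C bond forms, the furan-derived oxocarbenium ion may lose a proton faster than it closes onto the hindered bromine-bearing carbon, which would amount to Friedel–Crafts-type conjugate alkylation at the free α-position. Binding of the ester carbonyl to boron, cycloreversion on warming and incomplete facial or regiochemical selection are further risks.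

The fallback gives up catalysis. Compounds 3 and 6 are combined without Lewis acid under high pressure (about 12 kbar, CH2Cl2, rt). No zwitterion is expected there and pressure favours the adduct, so this should give the racemic adduct F1. Oxidation as in step 4 gives the racemic acid F2. This is resolved by crystallisation of its salt with 1-phenylethylamine, used as whichever enantiomer deposits the 1-phenylethylammonium salt F3 of the wanted acid. Acidification returns to the route at 8.

**Step 8.** The trimethylsilyl group may be lost under the basic peroxide. The free α-ketol could then be cleaved between C1 and C2 after peroxide addition to the ketone, or the benzoate could migrate. Base may also isomerise the epoxy enone through its C5 hydrogen.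

The fallback changes the protecting group. From 12, t-BuMe2SiOTf and Et3N give the tert-butyldimethylsilyl ether F4 of the epoxy enone. Its epoxidation as in step 8 gives the silylated bis-epoxide F5, and Et3N·3HF in MeCN removes the silyl group and returns to the route at 16.

**Step 9.** Regioselection between C5 and C6 may be poor because C5 is deactivated by the neighbouring oxirane. The benzoate may instead open the C3–C4 epoxy ketone, or the titanium alkoxide may exchange ester groups.

The fallback reverses the order of the last two steps. From 16, the selenoborate reduction of step 10 should first cleave only the epoxy ketone and give the epoxy β-hydroxy ketone F6. F6 has a single oxirane, flanked by a carbinol and no longer by an oxirane. Its opening with PhCO2H and Ti(OiPr)4 under direction of the C1 hydroxyl arrives directly at 19.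

**Step 10.** The alkoxide freed at C4 sits cis to the C5 benzoate and may take up the acyl group. Elimination of the new β-hydroxyl to the enone and selenide attack on an ester are lesser risks.

The fallback avoids an alkoxide. From 17, MgI2 in toluene/Et2O at low temperature opens the oxirane at C3 to the α-iodo-β-hydroxy ketone F7. Radical deiodination with Bu3SnH and Et3B/air at −20 °C then gives 19.

## Further compounds

F1 | step 3 | racemic 7 (both enantiomers) | O=C(c1ccccc1)OC[C@@]23O[C@@H](C[C@@]2(Br)C=O)C=C3.O=C(c1ccccc1)OC[C@]23O[C@H](C[C@]2(Br)C=O)C=C3
F2 | step 3 | racemic 8 (both enantiomers) | O=C(c1ccccc1)OC[C@@]23O[C@@H](C[C@@]2(Br)C(=O)O)C=C3.O=C(c1ccccc1)OC[C@]23O[C@H](C[C@]2(Br)C(=O)O)C=C3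
F3 | step 3 | 1-phenylethylammonium salt of 8 (one enantiomer of the amine, its configuration not encoded in the SMILES) | O=C(c1ccccc1)OC[C@@]23O[C@@H](C[C@@]2(Br)C(=O)[O-])C=C3.CC([NH3+])c1ccccc1
F4 | step 8 | 6-(benzoyloxymethyl)-6-(tert-butyldimethylsilyloxy)-4,5-epoxycyclohex-2-en-1-one (configured as 14) | O=C(OC[C@@]1(O[Si](C)(C)C(C)(C)C)C(=O)C=C[C@@H]2O[C@H]12)c1ccccc1
F5 | step 8 | tert-butyldimethylsilyl ether of 16 | O=C(OC[C@@]1(O[Si](C)(C)C(C)(C)C)C(=O)[C@H]2O[C@H]2[C@@H]3O[C@H]13)c1ccccc1
F6 | step 9 | 2-(benzoyloxymethyl)-2,5-dihydroxy-7-oxabicyclo[4.1.0]heptan-3-one (C1–OH cis to the oxirane, C4–OH trans to it in the target numbering) | O=C(OC[C@@]1(O)C(=O)C[C@@H](O)[C@@H]2O[C@H]12)c1ccccc1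
F7 | step 10 | C3-iodo derivative of 19 (iodine trans to the C4 hydroxyl) | O=C(OC[C@@]1(O)C(=O)[C@H](I)[C@@H](O)[C@@H](OC(=O)c2ccccc2)[C@@H]1O)c1ccccc1
A1 | alternative 1 | benzoic acid | O=C(O)c1ccccc1
A2 | alternative 1 | (1S,2R)-1,2-dihydroxycyclohexa-3,5-diene-1-carboxylic acid | OC(=O)[C@@]1(O)[C@H](O)C=CC=C1
A3 | alternative 2 | 2-benzoyloxy-3-(tert-butyldimethylsilyloxy)-5-oxohept-6-enal (configured as C5 and C4 of the target) | C=CC(=O)C[C@@H](O[Si](C)(C)C(C)(C)C)[C@@H](OC(=O)c1ccccc1)C=O
A4 | alternative 2 | 4-benzoyloxy-3-hydroxy-2-methylene-5-(tert-butyldimethylsilyloxy)cyclohexanone | C=C1C(=O)C[C@@H](O[Si](C)(C)C(C)(C)C)[C@@H](OC(=O)c2ccccc2)[C@@H]1O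
A5 | alternative 3 | D-mannose (open-chain form) | O=C[C@@H](O)[C@@H](O)[C@H](O)[C@H](O)CO
A6 | alternative 3 | cyclic enol ether (2-ethoxycyclohex-2-enol core; C4/C5 acetonide, C6 triisopropylsilyl ether, C7 benzoate) | O=C(c1ccccc1)OC[C@@]1(O)C(OCC)=C[C@H]2OC(C)(C)O[C@H]2[C@@H]1O[Si](C(C)C)(C(C)C)C(C)C
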